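Weigh the slopes first.

all flasks: left-handed substrate 0.20 M; right-handed substrate 0.20 M; free catalyst 10 mM

| flask | partner | remark |
|---|---|---|
| grey | 0.60 M | the very flask that is asked about, followed so far |
| green | 0.40 M | run made earlier |
| flask | 0.600 M |  |

| grey: time / min | grey: left-handed product / % | green: time / min | green: left-handed product / % |
|---|---|---|---|
| 0.250 | 0.6 | 0.417 | 1.2 |
| 0.667 | 2.1 | 1.33 | 2.6 |
| 1.33 | 3.1 | 2.50 | 3.7 |
| 2.00 | 5.2 | 4.00 | 5.3 |
| 3.00 | 6.3 | 5.00 | 6.7 |
| 4.00 | 8.5 | 6.00 | 7.4 |
| 5.00 | 9.3 | 8.00 | 8.8 |

(readings scatter by 0.5 percentage points)

- free catalyst is single-handed; left-handed substrate and right-handed substrate are mirror images of each other, charged as a racemate, each of them at the stated concentration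
- what is bound to the catalyst counts as converted
- no earlier run changes the charge of free catalyst; that part of a forecast is a guess

- apparent order in partner when 5.0 % of the left-handed substrate and right-handed substrate together are converted (percent change of the rate of making left-handed product for one percent more partner charged)
- apparent order in free catalyst when 5.0 % of the left-handed substrate and right-handed substrate together are converted (percent change of the rate of making left-handed product for one percent more free catalyst charged)

Read the order in partner from two rates, on windows whose product readings run across 5.0 %, taking product for conversion. The product in the grey run rises 5.4 percentage points from 1.33 min to 4.00 min, and in the green run 4.1 points from 1.33 min to 5.00 min.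

Now ask what each input costs if it is off. The catalyst charge is 10 mM in the grey run and 10 mM in the green run, so it cancels. The partner charges carry no stated scatter. The grey rise matters: one end reading off by 0.5 points moves the order by about 0.228. The green rise matters more, at 0.301, because it is smaller. Together the end readings of both windows leave 0.534 on the order; call this standard deviation the width of a two-run order.

Then take the number. The slopes are 0.0202 /min in grey and 0.0112 /min in green, as fractions of the substrates charged. So I read an order in partner of 1.46, give or take the width. No run varies the catalyst, so first order there is a guess.

The forecast gives 1.3 in partner, lower than my reading, and for free catalyst it guesses 0.9, on this ground: “Turnover through a bound catalyst implies about first order, perhaps less if aggregation occurs”.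

The flask gives 1.1 in partner and 1.2 in free catalyst.

    free catalyst + right-handed substrate ⇌ catalyst intermediate B (K = 1.10 /M, k = 2.20 /M/s)
    free catalyst + left-handed substrate ⇌ catalyst intermediate A (K = 2.00 /M, k = 5.30 /M/s)
    partner → decomposed reagent (k = 7.90 × 10⁻⁴ /s)
    partner + catalyst intermediate A → free catalyst + left-handed product (k = 0.120 /M/s)
    partner + free catalyst → spent catalyst (k = 0.00290 /M/s)
    partner + catalyst intermediate B → free catalyst + right-handed product (k = 0.0240 /M/s)

At 4.93 min in the flask, catalyst intermediate A falls back 50 times faster than it goes on, a pre-equilibrium. Put the width to use: the forecast's order in partner, read from the same grey and green runs, stands 0.200 above the flask's, less than the width of 0.534.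

The earlier runs and the new flask come from a simulation on assumed constants.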